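(The data were computed from invented constants; scatter was added.)

The pitfall in the delta flask is to take the final share of uncatalysed product from the last reading, 15.4 % at 20.0 min, when the two products there hold 83.0 % of the substrate charged and the rest has reached neither.

common to all: substrate 0.50 M

| flask | coupling partner | catalyst | remark | time |
|---|---|---|---|---|
| delta | 0.75 M | 2.5 mM | the very flask that is asked about, followed so far |  |
| epsilon | 0.75 M | 1.7 mM | run made earlier |  |
| flask | 0.750 M | 2.5 mM |  | 4.0 h |

| run | time / min | uncatalysed product / % | target / % |
|---|---|---|---|
| delta | 3.00 | 7.5 | 11.1 |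
| delta | 6.00 | 10.0 | 27.9 |
| delta | 10.0 | 12.4 | 46.6 |
| delta | 12.0 | 12.0 | 53.5 |
| delta | 15.0 | 13.0 | 61.2 |
| delta | 20.0 | 12.8 | 70.2 |
| epsilon | 15.0 | 16.5 | 45.1 |
| epsilon | 30.0 | 17.8 | 67.4 |
| epsilon | 50.0 | 17.9 | 77.0 |
| epsilon | 60.0 | 18.1 | 79.3 |
| epsilon | 80.0 | 18.0 | 80.6 |
| epsilon | 90.0 | 17.9 | 81.7 |

(standard deviation of a reading: 0.3 percentage points)

- the numbers in the tables scatter with a standard deviation of 0.3 percentage points
- candidate steps: substrate + catalyst -> catalyst + intermediate; coupling partner + catalyst + intermediate -> catalyst + target; substrate + coupling partner -> uncatalysed product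

- share of uncatalysed product in uncatalysed product plus target at 30 s
- share of uncatalysed product in uncatalysed product plus target at 4.0 h

Substrate either meets catalyst and becomes intermediate, which coupling partner and catalyst turn into target, or meets coupling partner and becomes uncatalysed product. The last epsilon reading accounts for 99.6 % of the charge, so I divide its ratio of target to uncatalysed product by its catalyst charge and get 2.68 mM⁻¹, the selectivity factor per unit of catalyst, the end ratio of the two products for each unit of catalyst charged. Taking that ratio as proportional to catalyst at these same charges of substrate and coupling partner, I reckon for the delta flask a ratio of 6.71 and a final share of 13.0 %, and the last reading of uncatalysed product in that flask, 12.8 % of the charge, stands close beside it.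

The forecast gives 76 % at 30 s and 12.8 % at 4.0 h, the later from the words “so the final share in delta, pooling both runs, is about 12.8%”.

The flask gives 78.2 % and 13.0 %, both within the margin.

    substrate + catalyst → catalyst + intermediate (k = 76.0 M⁻¹ min⁻¹)
    coupling partner + catalyst + intermediate → catalyst + target (k = 110 M⁻² min⁻¹)
    substrate + coupling partner → uncatalysed product (k = 0.0460 M⁻¹ min⁻¹)

In the delta flask the catalysed step uses substrate 5.5 times as fast as the uncatalysed step at the start and 6.3 times as fast at 0.0535 h, which are ratios of rates at two moments, whereas the carried end ratio of 6.71 is a ratio of amounts gathered over the whole run. In the neighbour flask with 0.630 mM of catalyst, the same factor gives a ratio of 1.69 and so a share of 37.2 %, and that flask gives 36.5 %.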